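**Retrosynthetic overview**
- Last operation is global O-debenzylation. Before it, ring F (pyran of the lower catechin unit) is closed by a C4–C4a bond onto ring D, whose two free positions are equivalent, so the 4→6 linkage is fixed by construction.
- Ring C (pyran of the upper ent-fisetinidol unit) is closed one stage earlier by a C4–C4a bond from the interflavan carbon onto ring A (quinone methide Friedel–Crafts closure), which sets C4.
- Key disconnection: the interflavan C4–C6 bond is cut as ArD–CH2. It is formed by nickel-catalysed radical cross-electrophile coupling of a ring D aryl iodide with an acyclic primary iodide, before either pyran ring exists.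
- C2/C3 of both units come from the two enantiomeric Sharpless epoxides of one cinnamyl alcohol, each opened at the benzylic carbon by a phenol with inversion.
- Ring order: rings B/E (catechol) and A/D (resorcinol) are bought as arenes; ring C is formed first, ring F last.

Target as read from the SMILES: upper unit 2S,3R,4R (2,3-trans-3,4-trans), lower unit 2R,3S.

Assumption: rotamers about the C4–C6 bond interconvert at room temperature and are treated as one compound; flavan numbering (C2, C3, C4, rings A–F) is also used for the acyclic precursors.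

**Step 1**
Reactants: 1 catechol
Product: 2 1,2-bis(benzyloxy)benzene
Conditions: BnBr (2.2 equiv), K2CO3, DMF, 60 °C
Reagents that add atoms: benzyl bromide, BrCc1ccccc1
Why: Williamson ether synthesis; benzyl ethers are chosen so that all phenols are released together in the last step.

**Step 2**
Reactants: 2 1,2-bis(benzyloxy)benzene
Product: 3 1,2-bis(benzyloxy)-4-bromobenzene
Conditions: NBS (1.05 equiv), MeCN, 0 °C to rt
Reagents that add atoms: N-bromosuccinimide, O=C1CCC(=O)N1Br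
Why: electrophilic aromatic bromination para to an alkoxy group; the two activated positions are equivalent, so one regioisomer forms.

**Step 3**
Reactants: 3 1,2-bis(benzyloxy)-4-bromobenzene; 4 acrolein
Product: 7 (2E)-3-[3,4-bis(benzyloxy)phenyl]prop-2-en-1-ol, via aryllithium 5 (not isolated), via branched allylic alcohol 6 (not isolated)
Conditions: n-BuLi, THF, −78 °C; 4, −78 °C; then 1 M aq H2SO4, THF, rt
Reagents that add atoms: water, O
Why: bromine–lithium exchange and 1,2-addition to the enal, then acid-catalysed allylic 1,3-hydroxyl transposition through the stabilised cinnamyl cation, which gives the conjugated E primary alcohol under thermodynamic control.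

**Step 4**
Reactants: 7 (2E)-3-[3,4-bis(benzyloxy)phenyl]prop-2-en-1-ol
Product: 8 [(2R,3R)-3-[3,4-bis(benzyloxy)phenyl]oxiran-2-yl]methanol
Conditions: Ti(OiPr)4 (10 mol%), D-(−)-diisopropyl tartrate (12 mol%), t-BuOOH (2 equiv), 4 Å molecular sieves, CH2Cl2, −20 °C
Reagents that add atoms: tert-butyl hydroperoxide, CC(C)(C)OO
Why: Sharpless asymmetric epoxidation of an E primary allylic alcohol; the D-tartrate ligand delivers oxygen to the face that gives the 2R,3R trans-epoxide, the source of C2 and C3 of the upper unit.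

**Step 5**
Reactants: 7 (2E)-3-[3,4-bis(benzyloxy)phenyl]prop-2-en-1-ol
Product: 9 [(2S,3S)-3-[3,4-bis(benzyloxy)phenyl]oxiran-2-yl]methanol
Conditions: Ti(OiPr)4 (10 mol%), L-(+)-diisopropyl tartrate (12 mol%), t-BuOOH (2 equiv), 4 Å molecular sieves, CH2Cl2, −20 °C
Reagents that add atoms: tert-butyl hydroperoxide, CC(C)(C)OO
Why: Sharpless asymmetric epoxidation with the enantiomeric ligand gives the 2S,3S trans-epoxide, the source of C2 and C3 of the lower unit.

**Step 6**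
Reactants: 10 resorcinol
Product: 11 3-(benzyloxy)phenol
Conditions: 10 (3 equiv), BnBr (1 equiv), K2CO3, acetone, reflux; chromatography
Reagents that add atoms: benzyl bromide, BrCc1ccccc1
Why: statistical mono-Williamson etherification; excess resorcinol suppresses the dibenzyl ether and is washed out with water.

**Step 7**
Reactants: 8 [(2R,3R)-3-[3,4-bis(benzyloxy)phenyl]oxiran-2-yl]methanol; 11 3-(benzyloxy)phenol
Product: 12 (2R,3S)-3-[3,4-bis(benzyloxy)phenyl]-3-[3-(benzyloxy)phenoxy]propane-1,2-diol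
Conditions: 11 (1.5 equiv), Cs2CO3 (0.2 equiv), DMF, 60 °C
Reagents that add atoms: none
Why: SN2 epoxide opening by phenoxide at the benzylic carbon; inversion there sets C2 (S), the carbinol carbon keeps its oxygen and becomes C3 (R), which is the 2,3-trans relationship.

**Step 8**
Reactants: 12 (2R,3S)-3-[3,4-bis(benzyloxy)phenyl]-3-[3-(benzyloxy)phenoxy]propane-1,2-diol
Product: 13 (1S,2S)-1-[3,4-bis(benzyloxy)phenyl]-1-[3-(benzyloxy)phenoxy]-3-iodopropan-2-ol
Conditions: PPh3 (1.2 equiv), I2 (1.2 equiv), imidazole (2.5 equiv), CH2Cl2, 0 °C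
Reagents that add atoms: iodine, II
Why: Appel-type (Garegg–Samuelsson) iodination, selective for the primary hydroxyl; no stereocentre is touched (the descriptor at the carbinol changes only because CH2I outranks the benzylic carbon).

**Step 9**
Reactants: 10 resorcinol
Product: 14 2-iodobenzene-1,3-diol
Conditions: I2 (1.05 equiv), NaHCO3 (1.1 equiv), H2O, 0 °C to rt
Reagents that add atoms: iodine, II
Why: electrophilic iodination of resorcinol in aqueous bicarbonate, which is known to give the 2-iodo isomer; this carbon becomes C6 of ring D.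

**Step 10**
Reactants: 14 2-iodobenzene-1,3-diol
Product: 17 2-iodo-5-(4,4,5,5-tetramethyl-1,3,2-dioxaborolan-2-yl)benzene-1,3-diol, via bis-O-boryl ether 15 (not isolated), via triboryl compound 16 (not isolated)
Conditions: HBpin (3.5 equiv), [Ir(OMe)(cod)]2 (1.5 mol%), 4,4'-di-tert-butyl-2,2'-bipyridine (3 mol%), THF, rt then 80 °C; MeOH quench
Reagents that add atoms: pinacolborane, B1OC(C)(C)C(C)(C)O1
Why: iridium-catalysed C–H borylation under steric control; the phenols are O-borylated in situ, the only C–H without an ortho substituent is C5, and the boryl group there is the masked oxygen of the future C8a; borylation precedes benzylation so that no benzyl ring C–H competes.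

**Step 11**
Reactants: 17 2-iodo-5-(4,4,5,5-tetramethyl-1,3,2-dioxaborolan-2-yl)benzene-1,3-diol
Product: 18 2-[3,5-bis(benzyloxy)-4-iodophenyl]-4,4,5,5-tetramethyl-1,3,2-dioxaborolane
Conditions: BnBr (2.3 equiv), K2CO3, DMF, rt
Reagents that add atoms: benzyl bromide, BrCc1ccccc1
Why: Williamson ether synthesis; the boronic ester and the aryl iodide are inert to carbonate at room temperature.

**Step 12 (key step)**
Reactants: 13 (1S,2S)-1-[3,4-bis(benzyloxy)phenyl]-1-[3-(benzyloxy)phenoxy]-3-iodopropan-2-ol; 18 2-[3,5-bis(benzyloxy)-4-iodophenyl]-4,4,5,5-tetramethyl-1,3,2-dioxaborolane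
Product: 19 (1S,2R)-1-[3,4-bis(benzyloxy)phenyl]-1-[3-(benzyloxy)phenoxy]-3-[2,6-bis(benzyloxy)-4-(4,4,5,5-tetramethyl-1,3,2-dioxaborolan-2-yl)phenyl]propan-2-ol
Conditions: 18 (1.2 equiv), NiI2 (10 mol%), 4,4'-di-tert-butyl-2,2'-bipyridine (10 mol%), NaI (0.25 equiv), pyridine (0.1 equiv), Mn powder (2 equiv), DMPU, 40 °C
Reagents that add atoms: none
Why: nickel-catalysed reductive cross-electrophile coupling. Monovalent nickel abstracts iodine from 13 to give the primary β-hydroxyalkyl radical at C4, which is captured by the aryl–nickel species from oxidative addition of 18 to zerovalent nickel; reductive elimination from trivalent nickel forms the C4–C6 bond. The boronic ester, benzyl ethers and the C2/C3 stereocentres are untouched, and any epoxide formed from 13 is reopened by iodide.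

**Step 13**
Reactants: 19 (1S,2R)-1-[3,4-bis(benzyloxy)phenyl]-1-[3-(benzyloxy)phenoxy]-3-[2,6-bis(benzyloxy)-4-(4,4,5,5-tetramethyl-1,3,2-dioxaborolan-2-yl)phenyl]propan-2-ol
Product: 20 3,5-bis(benzyloxy)-4-[(2R,3S)-3-[3,4-bis(benzyloxy)phenyl]-3-[3-(benzyloxy)phenoxy]-2-hydroxypropyl]phenol
Conditions: 30% aq H2O2 (3 equiv), NaHCO3 (cat.), THF/H2O, 0 °C to rt
Reagents that add atoms: hydrogen peroxide, OO
Why: oxidative ipso-hydroxylation of the arylboronic ester (1,2-aryl shift from boron to oxygen); it unveils the single free phenol of ring D, para to the interflavan CH2.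

**Step 14**
Reactants: 20 3,5-bis(benzyloxy)-4-[(2R,3S)-3-[3,4-bis(benzyloxy)phenyl]-3-[3-(benzyloxy)phenoxy]-2-hydroxypropyl]phenol
Product: 22 (2S,3R,4R)-7-(benzyloxy)-2-[3,4-bis(benzyloxy)phenyl]-4-[2,6-bis(benzyloxy)-4-hydroxyphenyl]chroman-3-ol, via para-quinone methide 21 (not isolated)
Conditions: DDQ (1.0 equiv), CH2Cl2, −40 °C, 15 min; then CF3CO2H (0.2 equiv), −40 to 0 °C
Reagents that add atoms: none
Why: Proposed new method: DDQ dehydrogenates the 4-alkylphenol to the para-quinone methide (all DDQ is spent before any product exists), and acid then triggers an intramolecular 1,6-Friedel–Crafts addition of ring A (carbon para to its benzyloxy group, about a thousand times more nucleophilic than the catechol ring B) to C4; a chair-like closure with the C2 aryl, C3 hydroxyl and ring D all pseudo-equatorial gives the all-trans 4R product, which is also the thermodynamic isomer. Closest known reaction types are DDQ oxidation of 4-alkylphenols to quinone methides, acid-catalysed 1,6-arylation of para-quinone methides and DDQ functionalisation of flavan C4.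

**Step 15**
Reactants: 22 (2S,3R,4R)-7-(benzyloxy)-2-[3,4-bis(benzyloxy)phenyl]-4-[2,6-bis(benzyloxy)-4-hydroxyphenyl]chroman-3-ol; 9 [(2S,3S)-3-[3,4-bis(benzyloxy)phenyl]oxiran-2-yl]methanol
Product: 23 (2S,3R)-3-[3,4-bis(benzyloxy)phenyl]-3-{3,5-bis(benzyloxy)-4-[(2S,3R,4R)-7-(benzyloxy)-2-[3,4-bis(benzyloxy)phenyl]-3-hydroxychroman-4-yl]phenoxy}propane-1,2-diol
Conditions: 9 (1.3 equiv), Cs2CO3 (0.3 equiv), DMF, 60 °C, argon
Reagents that add atoms: none
Why: SN2 epoxide opening by the ring D phenoxide at the benzylic carbon with inversion, setting lower C2 (R) and keeping lower C3 (S); the ring C hydroxyl is not deprotonated by carbonate.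

**Step 16**
Reactants: 23 (2S,3R)-3-[3,4-bis(benzyloxy)phenyl]-3-{3,5-bis(benzyloxy)-4-[(2S,3R,4R)-7-(benzyloxy)-2-[3,4-bis(benzyloxy)phenyl]-3-hydroxychroman-4-yl]phenoxy}propane-1,2-diol
Product: 24 (2S,3R)-3-[3,4-bis(benzyloxy)phenyl]-3-{3,5-bis(benzyloxy)-4-[(2S,3R,4R)-7-(benzyloxy)-2-[3,4-bis(benzyloxy)phenyl]-3-hydroxychroman-4-yl]-2-iodophenoxy}propane-1,2-diol
Conditions: NIS (1.0 equiv), CH2Cl2, −20 °C, dark
Reagents that add atoms: N-iodosuccinimide, O=C1CCC(=O)N1I
Why: electrophilic aromatic iodination; the 1,3,5-trioxygenated ring D is far more nucleophilic than rings A, B and E, and its two free positions are equivalent, so one equivalent gives a single mono-iodide.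

**Step 17**
Reactants: 24 (2S,3R)-3-[3,4-bis(benzyloxy)phenyl]-3-{3,5-bis(benzyloxy)-4-[(2S,3R,4R)-7-(benzyloxy)-2-[3,4-bis(benzyloxy)phenyl]-3-hydroxychroman-4-yl]-2-iodophenoxy}propane-1,2-diol
Product: 25 (2S,3R,4R)-7-(benzyloxy)-2-[3,4-bis(benzyloxy)phenyl]-4-{2,6-bis(benzyloxy)-4-[(1R,2R)-1-[3,4-bis(benzyloxy)phenyl]-2-hydroxy-3-iodopropoxy]-3-iodophenyl}chroman-3-ol
Conditions: PPh3 (1.2 equiv), I2 (1.2 equiv), imidazole (2.5 equiv), CH2Cl2, 0 °C
Reagents that add atoms: iodine, II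
Why: Appel-type iodination, selective for the only primary hydroxyl; the two secondary hydroxyls do not react at 0 °C.

**Step 18**
Reactants: 25 (2S,3R,4R)-7-(benzyloxy)-2-[3,4-bis(benzyloxy)phenyl]-4-{2,6-bis(benzyloxy)-4-[(1R,2R)-1-[3,4-bis(benzyloxy)phenyl]-2-hydroxy-3-iodopropoxy]-3-iodophenyl}chroman-3-ol
Product: 26 (2S,3R,4R)-7-(benzyloxy)-2-[3,4-bis(benzyloxy)phenyl]-4-{(2R,3S)-5,7-bis(benzyloxy)-2-[3,4-bis(benzyloxy)phenyl]-3-hydroxychroman-6-yl}chroman-3-ol
Conditions: NiI2 (20 mol%), 4,4'-di-tert-butyl-2,2'-bipyridine (20 mol%), NaI (0.5 equiv), pyridine (0.2 equiv), Mn powder (3 equiv), DMPU (0.01 M), 40 °C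
Reagents that add atoms: none
Why: Proposed new method: intramolecular version of the nickel-catalysed reductive aryl iodide/alkyl iodide coupling; the aryl iodide adds to zerovalent nickel, the primary radical from the alkyl iodide is captured by the tethered aryl–nickel centre, and reductive elimination closes the six-membered ring F (C4–C4a) without touching the stereocentres. Closest known reaction types are the intermolecular reductive cross-electrophile coupling of step 12 and the anionic ring closure of ortho-metalated aryl epoxyalkyl ethers to chroman-3-ols.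

**Step 19**
Reactants: 26 (2S,3R,4R)-7-(benzyloxy)-2-[3,4-bis(benzyloxy)phenyl]-4-{(2R,3S)-5,7-bis(benzyloxy)-2-[3,4-bis(benzyloxy)phenyl]-3-hydroxychroman-6-yl}chroman-3-ol
Product: 27 (2S,3R,4R)-2-(3,4-dihydroxyphenyl)-4-[(2R,3S)-2-(3,4-dihydroxyphenyl)-3,5,7-trihydroxychroman-6-yl]chroman-3,7-diol
Conditions: H2 (1 atm), Pd(OH)2/C (20 wt%), THF/MeOH 1:1, rt
Reagents that add atoms: none
Why: hydrogenolysis of the seven benzyl ethers; the pyran C2–O bonds and the interflavan bond survive these neutral conditions, as is usual for benzylated proanthocyanidins.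

**Compound list**
1 | catechol | Oc1ccccc1O | starting material
2 | 1,2-bis(benzyloxy)benzene | c1ccc(cc1)COc1ccccc1OCc1ccccc1 | intermediate
3 | 1,2-bis(benzyloxy)-4-bromobenzene | Brc1ccc(OCc2ccccc2)c(OCc2ccccc2)c1 | intermediate
4 | acrolein | C=CC=O | starting material
5 | [3,4-bis(benzyloxy)phenyl]lithium | [Li]c1ccc(OCc2ccccc2)c(OCc2ccccc2)c1 | intermediate (not isolated)
6 | rac-1-[3,4-bis(benzyloxy)phenyl]prop-2-en-1-ol | C=CC(O)c1ccc(OCc2ccccc2)c(OCc2ccccc2)c1 | intermediate (not isolated)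
7 | (2E)-3-[3,4-bis(benzyloxy)phenyl]prop-2-en-1-ol | OC/C=C/c1ccc(OCc2ccccc2)c(OCc2ccccc2)c1 | intermediate
8 | [(2R,3R)-3-[3,4-bis(benzyloxy)phenyl]oxiran-2-yl]methanol | OC[C@H]1O[C@@H]1c1ccc(OCc2ccccc2)c(OCc2ccccc2)c1 | intermediate
9 | [(2S,3S)-3-[3,4-bis(benzyloxy)phenyl]oxiran-2-yl]methanol | OC[C@@H]1O[C@H]1c1ccc(OCc2ccccc2)c(OCc2ccccc2)c1 | intermediate
10 | resorcinol | Oc1cccc(O)c1 | starting material
11 | 3-(benzyloxy)phenol | Oc1cccc(OCc2ccccc2)c1 | intermediate
12 | (2R,3S)-3-[3,4-bis(benzyloxy)phenyl]-3-[3-(benzyloxy)phenoxy]propane-1,2-diol | c1ccc(cc1)COc1cccc(c1)O[C@@H](c1ccc(OCc2ccccc2)c(OCc2ccccc2)c1)[C@H](O)CO | intermediate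
13 | (1S,2S)-1-[3,4-bis(benzyloxy)phenyl]-1-[3-(benzyloxy)phenoxy]-3-iodopropan-2-ol | c1ccc(cc1)COc1cccc(c1)O[C@@H](c1ccc(OCc2ccccc2)c(OCc2ccccc2)c1)[C@H](O)CI | intermediate
14 | 2-iodobenzene-1,3-diol | Oc1cccc(O)c1I | intermediate
15 | 2-iodo-1,3-bis[(4,4,5,5-tetramethyl-1,3,2-dioxaborolan-2-yl)oxy]benzene | Ic1c(OB2OC(C)(C)C(C)(C)O2)cccc1OB1OC(C)(C)C(C)(C)O1 | intermediate (not isolated)
16 | 2-iodo-5-(4,4,5,5-tetramethyl-1,3,2-dioxaborolan-2-yl)-1,3-bis[(4,4,5,5-tetramethyl-1,3,2-dioxaborolan-2-yl)oxy]benzene | Ic1c(OB2OC(C)(C)C(C)(C)O2)cc(B2OC(C)(C)C(C)(C)O2)cc1OB1OC(C)(C)C(C)(C)O1 | intermediate (not isolated)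
17 | 2-iodo-5-(4,4,5,5-tetramethyl-1,3,2-dioxaborolan-2-yl)benzene-1,3-diol | Oc1cc(B2OC(C)(C)C(C)(C)O2)cc(O)c1I | intermediate
18 | 2-[3,5-bis(benzyloxy)-4-iodophenyl]-4,4,5,5-tetramethyl-1,3,2-dioxaborolane | Ic1c(OCc2ccccc2)cc(B2OC(C)(C)C(C)(C)O2)cc1OCc1ccccc1 | intermediate
19 | (1S,2R)-1-[3,4-bis(benzyloxy)phenyl]-1-[3-(benzyloxy)phenoxy]-3-[2,6-bis(benzyloxy)-4-(4,4,5,5-tetramethyl-1,3,2-dioxaborolan-2-yl)phenyl]propan-2-ol | c1ccc(cc1)COc1cccc(c1)O[C@@H](c1ccc(OCc2ccccc2)c(OCc2ccccc2)c1)[C@H](O)Cc1c(OCc2ccccc2)cc(cc1OCc1ccccc1)B1OC(C)(C)C(C)(C)O1 | intermediate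
20 | 3,5-bis(benzyloxy)-4-[(2R,3S)-3-[3,4-bis(benzyloxy)phenyl]-3-[3-(benzyloxy)phenoxy]-2-hydroxypropyl]phenol | c1ccc(cc1)COc1cccc(c1)O[C@@H](c1ccc(OCc2ccccc2)c(OCc2ccccc2)c1)[C@H](O)Cc1c(OCc2ccccc2)cc(O)cc1OCc1ccccc1 | intermediate
21 | 3,5-bis(benzyloxy)-4-[(2R,3S)-3-[3,4-bis(benzyloxy)phenyl]-3-[3-(benzyloxy)phenoxy]-2-hydroxypropylidene]cyclohexa-2,5-dien-1-one | c1ccc(cc1)COc1cccc(c1)O[C@@H](c1ccc(OCc2ccccc2)c(OCc2ccccc2)c1)[C@H](O)C=C1C(OCc2ccccc2)=CC(=O)C=C1OCc1ccccc1 | intermediate (not isolated)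
22 | (2S,3R,4R)-7-(benzyloxy)-2-[3,4-bis(benzyloxy)phenyl]-4-[2,6-bis(benzyloxy)-4-hydroxyphenyl]chroman-3-ol | c1ccc(cc1)COc1ccc2c(c1)O[C@@H](c1ccc(OCc3ccccc3)c(OCc3ccccc3)c1)[C@H](O)[C@H]2c1c(OCc2ccccc2)cc(O)cc1OCc1ccccc1 | intermediate
23 | (2S,3R)-3-[3,4-bis(benzyloxy)phenyl]-3-{3,5-bis(benzyloxy)-4-[(2S,3R,4R)-7-(benzyloxy)-2-[3,4-bis(benzyloxy)phenyl]-3-hydroxychroman-4-yl]phenoxy}propane-1,2-diol | c1ccc(cc1)COc1ccc2c(c1)O[C@@H](c1ccc(OCc3ccccc3)c(OCc3ccccc3)c1)[C@H](O)[C@H]2c1c(OCc2ccccc2)cc(O[C@H](c2ccc(OCc3ccccc3)c(OCc3ccccc3)c2)[C@@H](O)CO)cc1OCc1ccccc1 | intermediate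
24 | (2S,3R)-3-[3,4-bis(benzyloxy)phenyl]-3-{3,5-bis(benzyloxy)-4-[(2S,3R,4R)-7-(benzyloxy)-2-[3,4-bis(benzyloxy)phenyl]-3-hydroxychroman-4-yl]-2-iodophenoxy}propane-1,2-diol | c1ccc(cc1)COc1ccc2c(c1)O[C@@H](c1ccc(OCc3ccccc3)c(OCc3ccccc3)c1)[C@H](O)[C@H]2c1c(OCc2ccccc2)c(I)c(O[C@H](c2ccc(OCc3ccccc3)c(OCc3ccccc3)c2)[C@@H](O)CO)cc1OCc1ccccc1 | intermediate
25 | (2S,3R,4R)-7-(benzyloxy)-2-[3,4-bis(benzyloxy)phenyl]-4-{2,6-bis(benzyloxy)-4-[(1R,2R)-1-[3,4-bis(benzyloxy)phenyl]-2-hydroxy-3-iodopropoxy]-3-iodophenyl}chroman-3-ol | c1ccc(cc1)COc1ccc2c(c1)O[C@@H](c1ccc(OCc3ccccc3)c(OCc3ccccc3)c1)[C@H](O)[C@H]2c1c(OCc2ccccc2)c(I)c(O[C@H](c2ccc(OCc3ccccc3)c(OCc3ccccc3)c2)[C@@H](O)CI)cc1OCc1ccccc1 | intermediate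
26 | (2S,3R,4R)-7-(benzyloxy)-2-[3,4-bis(benzyloxy)phenyl]-4-{(2R,3S)-5,7-bis(benzyloxy)-2-[3,4-bis(benzyloxy)phenyl]-3-hydroxychroman-6-yl}chroman-3-ol | c1ccc(cc1)COc1ccc2c(c1)O[C@@H](c1ccc(OCc3ccccc3)c(OCc3ccccc3)c1)[C@H](O)[C@H]2c1c(OCc2ccccc2)cc2c(c1OCc1ccccc1)C[C@H](O)[C@@H](c1ccc(OCc3ccccc3)c(OCc3ccccc3)c1)O2 | intermediate
27 | (2S,3R,4R)-2-(3,4-dihydroxyphenyl)-4-[(2R,3S)-2-(3,4-dihydroxyphenyl)-3,5,7-trihydroxychroman-6-yl]chroman-3,7-diol | Oc1ccc2c(c1)O[C@@H](c1ccc(O)c(O)c1)[C@H](O)[C@H]2c1c(O)cc2c(c1O)C[C@H](O)[C@@H](c1ccc(O)c(O)c1)O2 | target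

**Step count**
Total: 19 steps. Longest linear sequence: 14 steps (1, 2, 3, 4, 7, 8, 12, 13, 14, 15, 16, 17, 18, 19).

**Steps most likely to fail, with fallbacks**

Step 12. The aryl iodide 18 carries two ortho benzyloxy groups, so radical capture and reductive elimination at nickel may be slow, leaving reduction of 13 or homocoupling as the main outcome. The fallback replaces the radical coupling by a polar epoxide opening and sets out from 13 and 18. K2CO3 in MeOH closes 13 to the terminal epoxide (2R)-2-{(S)-[3,4-bis(benzyloxy)phenyl][3-(benzyloxy)phenoxy]methyl}oxirane F1. In a second flask, i-PrMgCl·LiCl (THF, −40 °C) converts 18 by iodine–magnesium exchange into [2,6-bis(benzyloxy)-4-(4,4,5,5-tetramethyl-1,3,2-dioxaborolan-2-yl)phenyl]magnesium chloride F2. With CuI (10 mol%), F2 opens F1 at the CH2 carbon, and NH4Cl work-up returns the route to 19.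

Step 14. The product 22 still has a phenol para to a doubly benzylic C–H and could be oxidised further, and the quinone methide could close with the wrong C4 configuration or onto ring B. The fallback separates oxidation from C–C bond formation and sets out from 20. DDQ in CH2Cl2/MeOH (4:1, 0 °C) traps the quinone methide as 3,5-bis(benzyloxy)-4-[(2R,3S)-3-[3,4-bis(benzyloxy)phenyl]-3-[3-(benzyloxy)phenoxy]-2-hydroxy-1-methoxypropyl]phenol F3 (both epimers at the methoxy-bearing carbon), which is isolated. BF3·OEt2 (CH2Cl2, −78 °C) then ionises the benzylic C–OMe bond and the cation closes onto ring A under kinetic control at low temperature, coming back to the route at 22.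

Step 18. The intramolecular nickel coupling is unprecedented on a substrate of this size, and the aryl iodide is again flanked by two oxygen substituents. The fallback is the anionic ring closure and sets out from 25. K2CO3 in MeOH gives the terminal epoxide (2S,3R,4R)-7-(benzyloxy)-2-[3,4-bis(benzyloxy)phenyl]-4-{2,6-bis(benzyloxy)-3-iodo-4-[(R)-[3,4-bis(benzyloxy)phenyl][(2S)-oxiran-2-yl]methoxy]phenyl}chroman-3-ol F4. i-PrMgCl·LiCl (2.2 equiv, THF, −40 °C; the first equivalent deprotonates the ring C hydroxyl) then gives the ring D arylmagnesium chloride as its chloromagnesium alkoxide F5. On warming with CuI (10 mol%), F5 opens the epoxide at CH2 in a six-membered ring closure and comes back to the route at 26.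

**Further compounds**
F1 | step 12 | (2R)-2-{(S)-[3,4-bis(benzyloxy)phenyl][3-(benzyloxy)phenoxy]methyl}oxirane | c1ccc(cc1)COc1cccc(c1)O[C@@H](c1ccc(OCc2ccccc2)c(OCc2ccccc2)c1)[C@H]1CO1
F2 | step 12 | [2,6-bis(benzyloxy)-4-(4,4,5,5-tetramethyl-1,3,2-dioxaborolan-2-yl)phenyl]magnesium chloride | Cl[Mg]c1c(OCc2ccccc2)cc(cc1OCc1ccccc1)B1OC(C)(C)C(C)(C)O1
F3 | step 14 | 3,5-bis(benzyloxy)-4-[(2R,3S)-3-[3,4-bis(benzyloxy)phenyl]-3-[3-(benzyloxy)phenoxy]-2-hydroxy-1-methoxypropyl]phenol (both epimers at C1 of the propyl chain) | c1ccc(cc1)COc1cccc(c1)O[C@@H](c1ccc(OCc2ccccc2)c(OCc2ccccc2)c1)[C@H](O)C(OC)c1c(OCc2ccccc2)cc(O)cc1OCc1ccccc1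
F4 | step 18 | (2S,3R,4R)-7-(benzyloxy)-2-[3,4-bis(benzyloxy)phenyl]-4-{2,6-bis(benzyloxy)-3-iodo-4-[(R)-[3,4-bis(benzyloxy)phenyl][(2S)-oxiran-2-yl]methoxy]phenyl}chroman-3-ol | c1ccc(cc1)COc1ccc2c(c1)O[C@@H](c1ccc(OCc3ccccc3)c(OCc3ccccc3)c1)[C@H](O)[C@H]2c1c(OCc2ccccc2)c(I)c(O[C@H](c2ccc(OCc3ccccc3)c(OCc3ccccc3)c2)[C@@H]2CO2)cc1OCc1ccccc1
F5 | step 18 | ring D arylmagnesium chloride of F4 as its ring C chloromagnesium alkoxide | c1ccc(cc1)COc1ccc2c(c1)O[C@@H](c1ccc(OCc3ccccc3)c(OCc3ccccc3)c1)[C@H](O[Mg]Cl)[C@H]2c1c(OCc2ccccc2)c([Mg]Cl)c(O[C@H](c2ccc(OCc3ccccc3)c(OCc3ccccc3)c2)[C@@H]2CO2)cc1OCc1ccccc1
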